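**Plan**
- Retrosynthesis: the two MOM ethers are removed last. Ring C is cut at C3–C4, meaning the formyl C–H of C4 adds across an enol ether C2=C3; this leaves an achiral aldehyde that is an isomer of the protected flavanone. Further cuts: the formyl C–C bond, the enol ether methylene (back to an aryl 3,4-dimethoxybenzoate), the ester C–O, the phenolic C–O and the aryl–geranyl bond.
- Forward: ring A is built one position at a time on resorcinol bis-MOM ether: geranyl between the two oxygens (directed lithiation), hydroxyl para to geranyl (sterically governed C–H borylation/oxidation), ester, methylenation to the 1-arylvinyl ether, formylation at one of two equivalent C–H bonds. The 6-geranyl pattern is therefore fixed by symmetry before ring C exists.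
- Ring C is closed in the penultimate step by an enantioselective rhodium-catalysed 6-endo hydroacylation; deprotection follows.
- Enabling feature: O1 joins C8a of ring A to C2. Written as the enol ether C8a–O1–C2(Ar)=C3H2, the terminal C3 lies within reach of the formyl carbon C4 on C4a, and the 1,1-disubstitution at C2 (aryl and aryloxy) blocks the five-ring alternative.
- Stereochemistry: C2 (S) is the only stereocentre and is set in the key step by the chiral bisphosphine during hydride transfer to C2. The E-alkene is carried in from geranyl bromide.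

Key step: step 6

In step 6 whichever DTBM-SEGPHOS enantiomer directs hydride to the required face of C2 is used. "Geranyl" means (2E)-3,7-dimethylocta-2,6-dien-1-yl throughout.

**Step 1**
Reactants: 1 1,3-bis(methoxymethoxy)benzene; 2 geranyl bromide
Product: 4 2-geranyl-1,3-bis(methoxymethoxy)benzene, via aryllithium 3 (not isolated)
Conditions: n-BuLi, THF, 0 °C to rt; CuBr·SMe2 (10 mol %), then 2, −20 °C to rt
Reagents that add atoms: n-butyllithium, [Li]CCCC (lithium of intermediate 3 only)
Why: Directed ortho metalation of a resorcinol bis-MOM ether occurs at the carbon between the two oxygens, and copper-catalysed SN2 allylation of the aryllithium by the primary allylic bromide should keep the E geometry.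

**Step 2**
Reactants: 4 2-geranyl-1,3-bis(methoxymethoxy)benzene
Product: 6 4-geranyl-3,5-bis(methoxymethoxy)phenol, via pinacol arylboronate 5 (not isolated)
Conditions: [Ir(cod)(OMe)]2 (1.5 mol %), 4,4'-di-tert-butyl-2,2'-bipyridine (3 mol %), B2pin2, THF, 60 °C; then aq NaOH, 30% H2O2, 0 °C
Reagents that add atoms: bis(pinacolato)diboron, CC1(C)OB(OC1(C)C)B1OC(C)(C)C(C)(C)O1 (boron of intermediate 5); hydrogen peroxide, OO (oxygen of 6)
Why: Iridium-catalysed C–H borylation is sterically controlled and should take the only C–H of 4 without an ortho substituent (para to geranyl) while the hindered trisubstituted alkenes stay untouched, and basic peroxide then oxidises the C–B bond to the phenol at the same position.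

**Step 3**
Reactants: 6 4-geranyl-3,5-bis(methoxymethoxy)phenol; 7 3,4-dimethoxybenzoyl chloride
Product: 8 4-geranyl-3,5-bis(methoxymethoxy)phenyl 3,4-dimethoxybenzoate
Conditions: Et3N, DMAP (10 mol %), CH2Cl2, 0 °C to rt
Reagents that add atoms: none
Why: DMAP-catalysed acylation of an unhindered phenol by an aroyl chloride is routine and leaves the MOM ethers and alkenes alone.

**Step 4**
Reactants: 8 4-geranyl-3,5-bis(methoxymethoxy)phenyl 3,4-dimethoxybenzoate
Product: 9 4-{1-[4-geranyl-3,5-bis(methoxymethoxy)phenoxy]ethenyl}-1,2-dimethoxybenzene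
Conditions: Cp2TiMe2 (2.5 equiv), toluene/THF, 65 °C, dark; filtration through basic Al2O3
Reagents that add atoms: dimethyltitanocene, C[Ti](C)(C1C=CC=C1)C1C=CC=C1
Why: Petasis methylenation, in which titanocene methylidene formed on heating converts the non-enolisable aryl ester carbonyl into the 1,1-disubstituted enol ether under non-acidic conditions that spare the MOM ethers and the acid-labile product.

**Step 5**
Reactants: 9 4-{1-[4-geranyl-3,5-bis(methoxymethoxy)phenoxy]ethenyl}-1,2-dimethoxybenzene
Product: 12 6-[1-(3,4-dimethoxyphenyl)ethenyloxy]-3-geranyl-2,4-bis(methoxymethoxy)benzaldehyde, via aryllithium 10 (not isolated), via lithium aminoalkoxide 11 (not isolated)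
Conditions: n-BuLi, TMEDA, THF, −78 to −20 °C; DMF, −78 to 0 °C; pH 7 phosphate buffer
Reagents that add atoms: n-butyllithium, [Li]CCCC (lithium of intermediates 10 and 11 only); N,N-dimethylformamide, CN(C)C=O
Why: Directed ortho metalation at the ring A C–H flanked by OMOM and the aryloxy oxygen (the two remaining ring A positions are equivalent, so the site is unambiguous) followed by DMF formylation and a neutral work-up that spares the enol ether.

**Step 6**
Reactants: 12 6-[1-(3,4-dimethoxyphenyl)ethenyloxy]-3-geranyl-2,4-bis(methoxymethoxy)benzaldehyde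
Product: 13 (2S)-2-(3,4-dimethoxyphenyl)-6-geranyl-5,7-bis(methoxymethoxy)chroman-4-one
Conditions: [Rh(cod)Cl]2 (2.5 mol %), DTBM-SEGPHOS (5.5 mol %, enantiomer chosen for (2S)-13), Na[B(3,5-(CF3)2C6H3)4] (5 mol %), anhydrous 1,4-dioxane, 80 °C
Reagents that add atoms: none
Why: Proposed new method: a cationic monovalent rhodium bisphosphine complex should insert into the formyl C–H bond of 12 to give an acyl hydride of trivalent rhodium, the tethered enol ether C2=C3 should bind, hydride should migrate to C2 to leave a seven-membered acyl–alkyl rhodacycle, and C–C reductive elimination should form C3–C4 and release the catalyst. The closest known reaction type is the rhodium/bisphosphine-catalysed enantioselective intramolecular hydroacylation of 1,1-disubstituted alkenes, which gives six-membered benzo-fused ketones from ortho-allylbenzaldehydes and five-membered ones from 2-substituted N-vinylindole-2-carbaldehydes; an aryl 1-arylvinyl ether has not served as the alkene partner. Ring C closes in the 6-endo-trig mode, the acyl carbon ending on the terminal CH2. The only stereocentre, C2, is created when hydride is delivered to one enantiotopic face of the enol ether inside the chiral pocket of DTBM-SEGPHOS, so the ligand alone controls it. The step needs endo over exo closure and hydroacylation over decarbonylation, β-aryloxy elimination and enol ether hydrolysis: the 1,1-disubstitution at C2 forces the exo path through a tertiary alkyl rhodium and a quaternary carbon, the flanking OMOM oxygen and the electron-rich ligand should disfavour CO extrusion, the Rh–C3–C2–O1 array is held in the rhodacycle away from the syn-coplanar geometry that elimination needs, and the medium is neutral and anhydrous. The trisubstituted geranyl alkenes are too hindered to insert, and the enol ether has no allylic hydrogen to isomerise.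

**Step 7**
Reactants: 13 (2S)-2-(3,4-dimethoxyphenyl)-6-geranyl-5,7-bis(methoxymethoxy)chroman-4-one
Product: 14 (2S)-2-(3,4-dimethoxyphenyl)-6-geranyl-5,7-dihydroxychroman-4-one (CNP0268555.1)
Conditions: 3 M aq HCl, MeOH, 40 °C
Reagents that add atoms: none
Why: Acid-catalysed acetal exchange removes both MOM ethers as dimethoxymethane; flavanones open to chalcones and racemise under base rather than under mild acid, and the geranyl chain should tolerate dilute acid at this temperature.

**Compound list**
1 | 1,3-bis(methoxymethoxy)benzene | COCOc1cccc(OCOC)c1 | starting material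
2 | geranyl bromide, (2E)-1-bromo-3,7-dimethylocta-2,6-diene | BrC/C=C(\C)CCC=C(C)C | starting material
3 | 2,6-bis(methoxymethoxy)phenyllithium | [Li]c1c(OCOC)cccc1OCOC | intermediate
4 | 2-geranyl-1,3-bis(methoxymethoxy)benzene | COCOc1cccc(OCOC)c1C/C=C(\C)CCC=C(C)C | intermediate
5 | 2-[4-geranyl-3,5-bis(methoxymethoxy)phenyl]-4,4,5,5-tetramethyl-1,3,2-dioxaborolane | COCOc1cc(B2OC(C)(C)C(C)(C)O2)cc(OCOC)c1C/C=C(\C)CCC=C(C)C | intermediate
6 | 4-geranyl-3,5-bis(methoxymethoxy)phenol | COCOc1cc(O)cc(OCOC)c1C/C=C(\C)CCC=C(C)C | intermediate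
7 | 3,4-dimethoxybenzoyl chloride | COc1ccc(C(=O)Cl)cc1OC | starting material
8 | 4-geranyl-3,5-bis(methoxymethoxy)phenyl 3,4-dimethoxybenzoate | COc1ccc(C(=O)Oc2cc(OCOC)c(C/C=C(\C)CCC=C(C)C)c(OCOC)c2)cc1OC | intermediate
9 | 4-{1-[4-geranyl-3,5-bis(methoxymethoxy)phenoxy]ethenyl}-1,2-dimethoxybenzene | COc1ccc(C(=C)Oc2cc(OCOC)c(C/C=C(\C)CCC=C(C)C)c(OCOC)c2)cc1OC | intermediate
10 | aryllithium of 9, lithium on the ring A carbon between the vinyloxy oxygen and an OMOM group | COc1ccc(C(=C)Oc2cc(OCOC)c(C/C=C(\C)CCC=C(C)C)c(OCOC)c2[Li])cc1OC | intermediate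
11 | lithium (dimethylamino)(aryl)methoxide, DMF adduct of 10 | COc1ccc(C(=C)Oc2cc(OCOC)c(C/C=C(\C)CCC=C(C)C)c(OCOC)c2C(O[Li])N(C)C)cc1OC | intermediate
12 | 6-[1-(3,4-dimethoxyphenyl)ethenyloxy]-3-geranyl-2,4-bis(methoxymethoxy)benzaldehyde | COc1ccc(C(=C)Oc2cc(OCOC)c(C/C=C(\C)CCC=C(C)C)c(OCOC)c2C=O)cc1OC | intermediate
13 | (2S)-2-(3,4-dimethoxyphenyl)-6-geranyl-5,7-bis(methoxymethoxy)chroman-4-one | COc1ccc([C@@H]2CC(=O)c3c(cc(OCOC)c(C/C=C(\C)CCC=C(C)C)c3OCOC)O2)cc1OC | intermediate
14 | (2S)-2-(3,4-dimethoxyphenyl)-6-geranyl-5,7-dihydroxychroman-4-one | COc1ccc([C@@H]2CC(=O)c3c(cc(O)c(C/C=C(\C)CCC=C(C)C)c3O)O2)cc1OC | target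

**Totals**
Total step count: 7. Longest linear sequence: 7 steps (1 to 14).

**Steps most likely to fail**

1. Step 6 (proposed new method). The acyl rhodium hydride may lose CO, the ring may close in the exo sense, the alkyl rhodium may expel the aryloxide, or hydride transfer may show poor facial selectivity. The fallback uses known chemistry, sets out from phenol 6 and forms the C2–aryl bond instead.
   - Magnesium-mediated ortho-formylation (MgCl2, Et3N, paraformaldehyde, MeCN, reflux) should give 3-geranyl-6-hydroxy-2,4-bis(methoxymethoxy)benzaldehyde F1.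
   - MeMgBr (THF, 0 °C) should give 1-[3-geranyl-6-hydroxy-2,4-bis(methoxymethoxy)phenyl]ethanol F2.
   - MnO2 (CH2Cl2) should give 1-[3-geranyl-6-hydroxy-2,4-bis(methoxymethoxy)phenyl]ethanone F3.
   - DMF dimethyl acetal (toluene, 90 °C) should give the enaminone (E)-3-(dimethylamino)-1-[3-geranyl-6-hydroxy-2,4-bis(methoxymethoxy)phenyl]prop-2-en-1-one F4.
   - F4 should close with loss of dimethylamine (AcOH, CH2Cl2) to 6-geranyl-5,7-bis(methoxymethoxy)chromen-4-one F5.
   - Asymmetric conjugate addition of 3,4-dimethoxyphenylboronic acid F6 to F5 (Pd(OCOCF3)2, the t-BuPyOx enantiomer that delivers 2S, NH4PF6, H2O, 1,2-dichloroethane, 60 °C) should give 13, where the route is rejoined.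

2. Step 5. The alkyllithium may deprotonate elsewhere (benzylic/allylic CH2, ring B) or add to the enol ether before directed metalation is complete. The fallback replaces deprotonation by halogen–lithium exchange and sets out from phenol 6.
   - NBS (1 equiv, CH2Cl2, −78 °C) should give 2-bromo-4-geranyl-3,5-bis(methoxymethoxy)phenol F7.
   - Acylation with 7 (Et3N, DMAP) should give 2-bromo-4-geranyl-3,5-bis(methoxymethoxy)phenyl 3,4-dimethoxybenzoate F8.
   - Cp2TiMe2 (toluene/THF, 65 °C) should give the bromo enol ether 4-{1-[2-bromo-4-geranyl-3,5-bis(methoxymethoxy)phenoxy]ethenyl}-1,2-dimethoxybenzene F9.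
   - n-BuLi (THF, −78 °C) should exchange bromine for lithium faster than any deprotonation and give aryllithium 10, where the route is rejoined (DMF then gives 12).

3. Step 2. The iridium boryl catalyst may borylate or hydroborate the geranyl alkenes, or steric control of the arene site may be incomplete. The fallback places the oxygen before the alkene-bearing chain and sets out from 1.
   - Borylation of 1 ([Ir(cod)(OMe)]2, 4,4'-di-tert-butyl-2,2'-bipyridine, B2pin2) should give 2-[3,5-bis(methoxymethoxy)phenyl]-4,4,5,5-tetramethyl-1,3,2-dioxaborolane F10.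
   - Oxidation (aq NaOH, H2O2) should give 3,5-bis(methoxymethoxy)phenol F11.
   - TIPSCl and imidazole (DMF) should give [3,5-bis(methoxymethoxy)phenoxy]triisopropylsilane F12.
   - Lithiation between the two OMOM groups (n-BuLi, THF, 0 °C; the bulky silyl ether shields its own neighbours) and copper-catalysed allylation with 2 should give [4-geranyl-3,5-bis(methoxymethoxy)phenoxy]triisopropylsilane F13.
   - TBAF (THF) should release phenol 6, where the route is rejoined.

**Further compounds**
F1 | step 6 | 3-geranyl-6-hydroxy-2,4-bis(methoxymethoxy)benzaldehyde | COCOc1cc(O)c(C=O)c(OCOC)c1C/C=C(\C)CCC=C(C)C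
F2 | step 6 | 1-[3-geranyl-6-hydroxy-2,4-bis(methoxymethoxy)phenyl]ethanol (racemic) | COCOc1cc(O)c(C(C)O)c(OCOC)c1C/C=C(\C)CCC=C(C)C
F3 | step 6 | 1-[3-geranyl-6-hydroxy-2,4-bis(methoxymethoxy)phenyl]ethanone | COCOc1cc(O)c(C(C)=O)c(OCOC)c1C/C=C(\C)CCC=C(C)C
F4 | step 6 | (E)-3-(dimethylamino)-1-[3-geranyl-6-hydroxy-2,4-bis(methoxymethoxy)phenyl]prop-2-en-1-one | COCOc1cc(O)c(C(=O)/C=C/N(C)C)c(OCOC)c1C/C=C(\C)CCC=C(C)C
F5 | step 6 | 6-geranyl-5,7-bis(methoxymethoxy)chromen-4-one | COCOc1cc2occc(=O)c2c(OCOC)c1C/C=C(\C)CCC=C(C)C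
F6 | step 6 | 3,4-dimethoxyphenylboronic acid | COc1ccc(B(O)O)cc1OC
F7 | step 5 | 2-bromo-4-geranyl-3,5-bis(methoxymethoxy)phenol | COCOc1cc(O)c(Br)c(OCOC)c1C/C=C(\C)CCC=C(C)C
F8 | step 5 | 2-bromo-4-geranyl-3,5-bis(methoxymethoxy)phenyl 3,4-dimethoxybenzoate | COc1ccc(C(=O)Oc2cc(OCOC)c(C/C=C(\C)CCC=C(C)C)c(OCOC)c2Br)cc1OC
F9 | step 5 | 4-{1-[2-bromo-4-geranyl-3,5-bis(methoxymethoxy)phenoxy]ethenyl}-1,2-dimethoxybenzene | COc1ccc(C(=C)Oc2cc(OCOC)c(C/C=C(\C)CCC=C(C)C)c(OCOC)c2Br)cc1OC
F10 | step 2 | 2-[3,5-bis(methoxymethoxy)phenyl]-4,4,5,5-tetramethyl-1,3,2-dioxaborolane | COCOc1cc(OCOC)cc(B2OC(C)(C)C(C)(C)O2)c1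
F11 | step 2 | 3,5-bis(methoxymethoxy)phenol | COCOc1cc(O)cc(OCOC)c1
F12 | step 2 | [3,5-bis(methoxymethoxy)phenoxy]triisopropylsilane | COCOc1cc(O[Si](C(C)C)(C(C)C)C(C)C)cc(OCOC)c1
F13 | step 2 | [4-geranyl-3,5-bis(methoxymethoxy)phenoxy]triisopropylsilane | COCOc1cc(O[Si](C(C)C)(C(C)C)C(C)C)cc(OCOC)c1C/C=C(\C)CCC=C(C)C
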